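The twofold-symmetric biflavanone is cut at the C3–C3'' bond and at both O1–C2 bonds, which returns two molecules of one 4-hydroxychalcone. The key step exploits the fact that each half is joined at C3, the carbon alpha to the C4 ketone, and carries a para-oxygenated ring B on C2. Oxidation of the ring B phenol couples two radicals at C3, and the ring A 2'-hydroxyls then add to C2 and C2'' of the resulting bis(quinone methide) under a chiral phosphoric acid, closing both rings C and setting all four stereocentres. The precursor is a 4'-benzyloxy-2'-hydroxy-6'-methoxychalcone whose ring B phenol is flanked by two bromines that block, acidify and are later removed.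

Key step: step 3

Remark: flavanone numbering is used (ring C holds O1, C2, C3, C4; ring B sits on C2; the second half carries double primes), and the (R)-configured phosphoric acid of step 3 is assumed to favour the 2S,2''S closure; if the opposite sense is found, its (S)-enantiomer is used with no other change.

Step 1
Reactants: 1 2',4'-dihydroxy-6'-methoxyacetophenone; 2 benzyl bromide
Product: 3 4'-(benzyloxy)-2'-hydroxy-6'-methoxyacetophenone
Conditions: K2CO3 (1.2 equiv), acetone, reflux
Reagents that add atoms: none
Why: Williamson ether synthesis: the 4'-hydroxyl, para to the acetyl group and not hydrogen-bonded, is the more acidic and accessible phenol, whereas the 2'-hydroxyl is tied up in a chelate with the carbonyl and should stay free when one equivalent of 2 is used.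

Step 2
Reactants: 3 4'-(benzyloxy)-2'-hydroxy-6'-methoxyacetophenone; 4 3,5-dibromo-4-hydroxybenzaldehyde
Product: 5 (E)-1-[4-(benzyloxy)-2-hydroxy-6-methoxyphenyl]-3-(3,5-dibromo-4-hydroxyphenyl)prop-2-en-1-one
Conditions: BF3·OEt2 (3 equiv), 1,4-dioxane, rt; aq. NaHCO3 work-up
Reagents that add atoms: none
Why: Lewis acid mediated Claisen–Schmidt (aldol) condensation: BF3·OEt2 enolises the chelated methyl ketone and activates the aldehyde while the acidic dibromophenol stays protonated (under base it would become an unreactive phenolate), and dehydration of the aldol should give the conjugated E-enone as the more stable isomer.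

Step 3
Reactants: 5 (E)-1-[4-(benzyloxy)-2-hydroxy-6-methoxyphenyl]-3-(3,5-dibromo-4-hydroxyphenyl)prop-2-en-1-one (two molecules)
Product: 7 (2S,3R,2''S,3''R)-7,7''-bis(benzyloxy)-3',5',3''',5'''-tetrabromo-4',4'''-dihydroxy-5,5''-dimethoxy-3,3''-biflavanone, via bis(quinone methide) 6 (not isolated)
Conditions: Ag2O (1.2 equiv), 4 Å MS, CH2Cl2, 0 °C, dark; cold filtration through Celite; then (R)-3,3'-bis(2,4,6-triisopropylphenyl)-1,1'-binaphthyl-2,2'-diyl hydrogen phosphate (10 mol %), toluene/CH2Cl2, −40 °C → rt, 12 h
Reagents that add atoms: none
Why: Proposed new method: Ag2O turns the acidic dibromophenol of ring B, the only phenol that is neither chelated nor etherified, into a phenoxyl radical whose spin density extends through the enone to the carbon alpha to the ketone, so two radicals join at C3–C3'' to give bis(quinone methide) 6, and once the silver is filtered off the phosphoric acid hydrogen-bonds each quinone methide carbonyl and each 2'-hydroxyl and guides O1 onto C2 and O1'' onto C2'', re-aromatising ring B. The closest known reaction types are the oxidative 8–8 dimerisation of 4-hydroxycinnamates, whose bis(quinone methides) are captured by internal oxygen nucleophiles, and chiral phosphoric acid catalysed 1,6-additions to para-quinone methides; their merger on a chalcone in enantioselective form is without precedent. Each ring C closes in a 6-exo-trig mode, the phenol oxygen attacking the ring carbon C2 of the exocyclic C2=C1' bond. C2 and C2'' should be set by the chiral phosphate, which selects the face of each quinone methide, whereas C3 and C3'' are set relative to them by allylic strain in the closure (C3–H eclipses the C2=C1' bond, which leads to the trans ring) and by acid-mediated enolisation of the ketones, which moves any cis ring to the more stable trans,trans arrangement. The step needs C3–C3'' coupling in preference to C–O and ortho-carbon coupling, which the two bromines secure by occupying both ortho positions of ring B and shielding the phenoxyl oxygen, and it needs ring closure to outrun tautomerisation of the quinone methide, which the 2'-hydroxyl placed for a six-membered closure and the cold, base-free second stage should secure. Because two like centres are created, a wrong closure at one C2 ends mostly in the separable meso diastereomer, which should raise the enantiomeric purity of the twofold-symmetric product.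

Step 4
Reactants: 7 (2S,3R,2''S,3''R)-7,7''-bis(benzyloxy)-3',5',3''',5'''-tetrabromo-4',4'''-dihydroxy-5,5''-dimethoxy-3,3''-biflavanone
Product: 8 (2S,3R,2''S,3''R)-7,7''-bis(benzyloxy)-3',5',3''',5'''-tetrabromo-4',5,4''',5''-tetramethoxy-3,3''-biflavanone
Conditions: Me3SiCHN2 (2 M in hexanes, 6 equiv), toluene/MeOH (4:1), 0 °C → rt
Reagents that add atoms: trimethylsilyldiazomethane, C[Si](C)(C)C=[N+]=[N-]
Why: O-Methylation of acidic phenols with trimethylsilyldiazomethane in methanol: the two dibromophenols are acidic enough to protonate the reagent and are methylated through the diazomethane released in the flask without added base, so ring C, which can open under base, and the enolisable C3 centres are not disturbed, and no other free hydroxyl is present to compete.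

Step 5
Reactants: 8 (2S,3R,2''S,3''R)-7,7''-bis(benzyloxy)-3',5',3''',5'''-tetrabromo-4',5,4''',5''-tetramethoxy-3,3''-biflavanone
Product: 9 4',4''',5,5''-tetramethylchamaejasmin, (2S,3R,2''S,3''R)-7,7''-dihydroxy-4',5,4''',5''-tetramethoxy-3,3''-biflavanone
Conditions: H2 (1 atm), 10% Pd/C, NaOAc (6 equiv), EtOAc/MeOH (1:1), rt
Reagents that add atoms: none
Why: Catalytic hydrogenolysis over Pd/C: the four aryl C–Br bonds (hydrodehalogenation) and the two benzyl ethers are cleaved in one operation, NaOAc neutralises the HBr so that ring C never meets strong acid, and the aryl ketones, the methyl ethers and the already thermodynamic trans,trans stereocentres should be untouched at 1 atm and rt.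

Compound list
1 | 2',4'-dihydroxy-6'-methoxyacetophenone | COc1cc(O)cc(O)c1C(C)=O | starting material
2 | benzyl bromide | BrCc1ccccc1 | starting material
3 | 4'-(benzyloxy)-2'-hydroxy-6'-methoxyacetophenone | COc1cc(OCc2ccccc2)cc(O)c1C(C)=O | intermediate
4 | 3,5-dibromo-4-hydroxybenzaldehyde | O=Cc1cc(Br)c(O)c(Br)c1 | starting material
5 | (E)-1-[4-(benzyloxy)-2-hydroxy-6-methoxyphenyl]-3-(3,5-dibromo-4-hydroxyphenyl)prop-2-en-1-one | COc1cc(OCc2ccccc2)cc(O)c1C(=O)/C=C/c1cc(Br)c(O)c(Br)c1 | intermediate
6 | bis(quinone methide): 1,4-bis[4-(benzyloxy)-2-hydroxy-6-methoxyphenyl]-2,3-bis[(3,5-dibromo-4-oxocyclohexa-2,5-dien-1-ylidene)methyl]butane-1,4-dione, formed in the flask as the meso and racemic forms at the two sp3 carbons (configuration left open) | COc1cc(OCc2ccccc2)cc(O)c1C(=O)C(C=C1C=C(Br)C(=O)C(Br)=C1)C(C=C1C=C(Br)C(=O)C(Br)=C1)C(=O)c1c(O)cc(OCc2ccccc2)cc1OC | intermediate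
7 | (2S,3R,2''S,3''R)-7,7''-bis(benzyloxy)-3',5',3''',5'''-tetrabromo-4',4'''-dihydroxy-5,5''-dimethoxy-3,3''-biflavanone (both rings C 2,3-trans) | Oc1c(Br)cc([C@H]2Oc3cc(OCc4ccccc4)cc(OC)c3C(=O)[C@@H]2[C@H]2C(=O)c3c(OC)cc(OCc4ccccc4)cc3O[C@@H]2c2cc(Br)c(O)c(Br)c2)cc1Br | intermediate
8 | (2S,3R,2''S,3''R)-7,7''-bis(benzyloxy)-3',5',3''',5'''-tetrabromo-4',5,4''',5''-tetramethoxy-3,3''-biflavanone | COc1c(Br)cc([C@H]2Oc3cc(OCc4ccccc4)cc(OC)c3C(=O)[C@@H]2[C@H]2C(=O)c3c(OC)cc(OCc4ccccc4)cc3O[C@@H]2c2cc(Br)c(OC)c(Br)c2)cc1Br | intermediate
9 | 4',4''',5,5''-tetramethylchamaejasmin, (2S,3R,2''S,3''R)-7,7''-dihydroxy-4',5,4''',5''-tetramethoxy-3,3''-biflavanone | COc1ccc([C@H]2Oc3cc(O)cc(OC)c3C(=O)[C@@H]2[C@H]2C(=O)c3c(OC)cc(O)cc3O[C@@H]2c2ccc(OC)cc2)cc1 | target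

Total step count: 5
Longest linear sequence: 5 steps (1 → 3 → 5 → 7 → 8 → 9)

Steps most likely to fail

1. Step 3 (proposed new method).
- What may go wrong: the phenoxyl radicals may couple through oxygen or at a bromine-bearing ring carbon instead of at C3. The quinone methide may tautomerise to the aromatic diene before it is captured. Ring closure may proceed without the acid and so erode the enantioselectivity. Equilibration at C3 may stay incomplete.
- Fallback (known chemistry, setting out from 5 and coming back at 7): the dimerisation is run in its non-asymmetric biomimetic form, Ag2O in benzene/acetone at rt without chiral additive, so that bis(quinone methide) 6 closes spontaneously. If needed, a short treatment with catalytic TsOH in CH2Cl2 equilibrates C3. This should give racemic trans,trans material, that is 7 together with its (2R,3S,2''R,3''S) enantiomer F1, besides the meso (2S,3R,2''R,3''S) diastereomer F2, which is removed on silica gel. The racemate is then resolved by preparative HPLC on a chiral stationary phase (amylose tris(3,5-dimethylphenylcarbamate)), and 7 re-enters the route before step 4.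

2. Step 2.
- What may go wrong: slow aldol addition to an electron-rich, acidic aldehyde, acid-induced isomerisation of the 2'-hydroxychalcone to the flavanone, or partial loss of the benzyl ether under the Lewis acid.
- Fallback (setting out from 4 and coming back at 5): the phenol of 4 is masked with chloromethyl methyl ether and K2CO3 in acetone to give 3,5-dibromo-4-(methoxymethoxy)benzaldehyde F3. Classical base-mediated Claisen–Schmidt condensation of this aldehyde with 3 (KOH, EtOH, rt) should give the methoxymethyl-protected (E)-chalcone F4. HCl in MeOH at rt then removes the acetal and delivers 5.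

3. Step 5.
- What may go wrong: bromide poisoning of the heterogeneous catalyst with incomplete debromination, or over-reduction (hydrogenolysis of the benzylic C2–O1 bond, reduction of the ketones) when the reaction is forced.
- Fallback (setting out from 8 and coming back at 9): the two tasks are separated. A homogeneous formate reduction (Pd(PPh3)4, HCO2Na, DMF, 80 °C) removes the four bromines and should give (2S,3R,2''S,3''R)-7,7''-bis(benzyloxy)-4',5,4''',5''-tetramethoxy-3,3''-biflavanone F5. Its benzyl ethers are then cleaved by a short, halide-free hydrogenolysis (H2, Pd(OH)2/C, EtOAc, rt) to give 9.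

Further compounds
F1 | step 3 | (2R,3S,2''R,3''S)-7,7''-bis(benzyloxy)-3',5',3''',5'''-tetrabromo-4',4'''-dihydroxy-5,5''-dimethoxy-3,3''-biflavanone (enantiomer of 7) | Oc1c(Br)cc([C@@H]2Oc3cc(OCc4ccccc4)cc(OC)c3C(=O)[C@H]2[C@@H]2C(=O)c3c(OC)cc(OCc4ccccc4)cc3O[C@H]2c2cc(Br)c(O)c(Br)c2)cc1Br
F2 | step 3 | (2S,3R,2''R,3''S)-7,7''-bis(benzyloxy)-3',5',3''',5'''-tetrabromo-4',4'''-dihydroxy-5,5''-dimethoxy-3,3''-biflavanone (meso diastereomer of 7) | Oc1c(Br)cc([C@H]2Oc3cc(OCc4ccccc4)cc(OC)c3C(=O)[C@@H]2[C@@H]2C(=O)c3c(OC)cc(OCc4ccccc4)cc3O[C@H]2c2cc(Br)c(O)c(Br)c2)cc1Br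
F3 | step 2 | 3,5-dibromo-4-(methoxymethoxy)benzaldehyde | COCOc1c(Br)cc(C=O)cc1Br
F4 | step 2 | (E)-1-[4-(benzyloxy)-2-hydroxy-6-methoxyphenyl]-3-[3,5-dibromo-4-(methoxymethoxy)phenyl]prop-2-en-1-one | COCOc1c(Br)cc(/C=C/C(=O)c2c(O)cc(OCc3ccccc3)cc2OC)cc1Br
F5 | step 5 | (2S,3R,2''S,3''R)-7,7''-bis(benzyloxy)-4',5,4''',5''-tetramethoxy-3,3''-biflavanone | COc1ccc([C@H]2Oc3cc(OCc4ccccc4)cc(OC)c3C(=O)[C@@H]2[C@H]2C(=O)c3c(OC)cc(OCc4ccccc4)cc3O[C@@H]2c2ccc(OC)cc2)cc1
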